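**Plan**
1. Cuts: the six O–benzyl bonds; the C4 carbonyl back to a C4–O ether carrying a chiral auxiliary; ring C of the flavanone at C4–C4a and C2–C3 in one formal [4+2] disconnection (O-aryl oxocarbenium ion + enol ether); the enol ether at its aryl–vinyl bond; the flavone at its pyranone ring.
2. Enabling feature: C2 is an acetal-level benzylic carbon between O1 and the para-oxygenated ring B, and C4a is an ortho carbon of phloroglucinol ring A (ortho to O1 and C5–O, para to C7–O, both ortho positions equivalent). The unit C4a=C8a–O1=C2(+) is therefore a cationic 2-oxadiene that takes up a C3=C4 enol ether.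
3. Forward: flavone of the lower unit (Claisen–Schmidt, I2/DMSO) → chiral (E)-alkoxyvinyl group by Suzuki coupling → ring C of the flavanone closed onto ring A in the key step → C4 oxidized to the ketone → benzyl ethers removed.
4. Stereochemistry: the (1R,2S)-2-phenylcyclohexyl group on the enol ether oxygen fixes the face of C3; the anti topicity of the cycloaddition places C2 trans to C3; the C4 centre is erased by oxidation; 2,3-trans is also the thermodynamic arrangement.

Key step: step 9

Assumption: the sense of π-facial induction by the (1R,2S)-2-phenylcyclohexyl group is taken from the shielding model of the s-trans enol ether; if it proves opposite, the equally available (1S,2R) alcohol is used with no other change.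

**Step 1**
Reactants: 1 4-(benzyloxy)benzaldehyde
Product: 2 1-(benzyloxy)-4-(dimethoxymethyl)benzene
Conditions: HC(OMe)3, MeOH, p-TsOH·H2O (cat.), rt; then NaHCO3
Reagents that add atoms: trimethyl orthoformate, COC(OC)OC; methanol, CO
Why: Acid-catalysed acetalization, driven by the orthoformate as water scavenger, should give the dimethyl acetal that serves as precursor of the α-chloro ether.

**Step 2**
Reactants: 2 1-(benzyloxy)-4-(dimethoxymethyl)benzene; 3 3,5-bis(benzyloxy)phenol
Product: 5 1,3-bis(benzyloxy)-5-{[4-(benzyloxy)phenyl](methoxy)methoxy}benzene (racemic mixed O-aryl O-methyl acetal), via α-chloro ether 4 (not isolated)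
Conditions: AcCl (1.05 equiv), SOCl2 (2 mol %), CH2Cl2, 0 °C→rt, evaporate; then 3, i-Pr2NEt, CH2Cl2, 0 °C
Reagents that add atoms: none
Why: Acetyl chloride exchanges one methoxy group for chloride (α-halo ether formation) and the phenol then displaces chloride at oxygen as in a MOM protection, so the mixed acetal should form without acid that would ionize it.

**Step 3**
Reactants: 6 1-[2,4-bis(benzyloxy)-6-hydroxyphenyl]ethan-1-one; 7 4-(benzyloxy)-3-bromobenzaldehyde
Product: 8 (E)-1-[2,4-bis(benzyloxy)-6-hydroxyphenyl]-3-[4-(benzyloxy)-3-bromophenyl]prop-2-en-1-one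
Conditions: KOH (50% aq), EtOH/THF, rt
Reagents that add atoms: none
Why: Claisen–Schmidt condensation of the acetophenone enolate on the non-enolizable aldehyde, followed by E1cB dehydration, should give the (E)-2'-hydroxychalcone.

**Step 4**
Reactants: 8 (E)-2'-hydroxychalcone
Product: 9 5,7-bis(benzyloxy)-2-[4-(benzyloxy)-3-bromophenyl]-4H-chromen-4-one
Conditions: I2 (10 mol %), DMSO, 130 °C
Reagents that add atoms: none
Why: Iodine-catalysed oxidative cyclization of a 2'-hydroxychalcone in DMSO (the terminal oxidant) should give the flavone, the aryl bromide and benzyl ethers being inert.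

**Step 5**
Reactants: 10 (1R,2S)-2-phenylcyclohexan-1-ol
Product: 12 (1R,2S)-1-{[(E)-1,2-dichloroethenyl]oxy}-2-phenylcyclohexane, via potassium alkoxide 11 (not isolated)
Conditions: KH, THF, 0 °C→rt; then Cl2C=CHCl, −50 °C→rt
Reagents that add atoms: trichloroethylene, ClC=C(Cl)Cl
Why: Anti addition of the alkoxide to dichloroacetylene formed in the flask from trichloroethylene (elimination–addition) is the standard entry to 1,2-dichlorovinyl ethers of secondary alcohols and leaves the carbinol stereocentres untouched.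

**Step 6**
Reactants: 12 (1R,2S)-1-{[(E)-1,2-dichloroethenyl]oxy}-2-phenylcyclohexane
Product: 14 (1R,2S)-1-(ethynyloxy)-2-phenylcyclohexane, via lithium alkoxyacetylide 13 (not isolated)
Conditions: n-BuLi (2.5 equiv), THF, −78→−40 °C; then MeOH, −78 °C→rt
Reagents that add atoms: none
Why: Two equivalents of n-BuLi convert the dichlorovinyl ether into the lithium alkoxyacetylide by elimination of LiCl and chlorine–lithium exchange, and protonation should give the terminal ynol ether, which is kept at or below room temperature to avoid retro-ene loss of ketene.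

**Step 7**
Reactants: 14 (1R,2S)-1-(ethynyloxy)-2-phenylcyclohexane
Product: 15 4,4,5,5-tetramethyl-2-[(E)-2-{[(1R,2S)-2-phenylcyclohexyl]oxy}ethenyl]-1,3,2-dioxaborolane
Conditions: HBpin, Cp2ZrHCl (5 mol %), Et3N (10 mol %), CH2Cl2, rt
Reagents that add atoms: pinacolborane, CC1(C)OBOC1(C)C
Why: Zirconium-catalysed syn hydroboration of a terminal alkyne places boron on the terminal carbon and should give the (E)-2-alkoxyvinylboronate, as it does for ethoxyacetylene.

**Step 8**
Reactants: 9 5,7-bis(benzyloxy)-2-[4-(benzyloxy)-3-bromophenyl]-4H-chromen-4-one; 15 (E)-alkoxyvinylboronate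
Product: 16 5,7-bis(benzyloxy)-2-{4-(benzyloxy)-3-[(E)-2-{[(1R,2S)-2-phenylcyclohexyl]oxy}ethenyl]phenyl}-4H-chromen-4-one
Conditions: PdCl2(dppf) (5 mol %), K3PO4, 1,4-dioxane/H2O (5:1), 80 °C
Reagents that add atoms: none
Why: Suzuki–Miyaura coupling of an aryl bromide with an alkenylboronate proceeds with retention of alkene geometry, and the basic medium should leave the enol ether and the flavone intact.

**Step 9**
Reactants: 5 mixed O-aryl O-methyl acetal (1.5 equiv); 16 chiral (E)-enol ether
Product: 19 5,7-bis(benzyloxy)-2-{4-(benzyloxy)-3-[(2R,3R,4R)-5,7-bis(benzyloxy)-2-[4-(benzyloxy)phenyl]-4-{[(1R,2S)-2-phenylcyclohexyl]oxy}-3,4-dihydro-2H-chromen-3-yl]phenyl}-4H-chromen-4-one (2,3-trans-3,4-trans), via aryl oxocarbenium triflate 17 (not isolated), via alkoxycarbenium triflate 18 (not isolated)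
Conditions: TMSOTf (2.5 equiv), 2,6-di-tert-butyl-4-methylpyridine (3 equiv), CH2Cl2, −78→−40 °C; Et3N then NaHCO3 (aq) at −78 °C
Reagents that add atoms: none
Why: Proposed new method: TMSOTf removes the methoxy group of 5 to give the O-aryl oxocarbenium ion 17, the β-carbon of enol ether 16 (C3) adds to its carbon (C2) to give alkoxycarbenium ion 18, and the ortho carbon C4a of ring A closes onto C4 with loss of a proton, a formal inverse-electron-demand [4+2] cycloaddition of a cationic 2-oxadiene. The closest known reaction types are the oxa-Povarov reaction of aryl oxocarbenium ions with alkenes, the Povarov reaction with enol ethers, and Lewis acid promoted [4+2] cycloadditions of cationic heterodienes with vinyl ethers of trans-2-phenylcyclohexanol. Ring C is the only ring closed, by a 6-exo-trig Friedel–Crafts attack on the exocyclic C4=O(+) bond after the intermolecular C2–C3 bond formation. C3 is controlled by the auxiliary, whose phenyl group covers one face of the s-trans enol ether; C2 follows from the antiperiplanar (alkoxy-endo) approach of the (E)-oxocarbenium ion, which places the two aryl groups trans; C4 follows from the (E)-alkene geometry and equatorial closure and is removed in step 10. The step needs the enol ether and not an arene to capture 17, ionization of 5 by loss of methoxide, and closure at one ring position: the enol ether is the strongest π-nucleophile present, the more basic methoxy oxygen is silylated first, and the two ortho positions of ring A are equivalent and activated by three oxygen atoms. Minor stereoisomers are diastereomers of 19 because the auxiliary is still attached, and should be removable by chromatography.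

**Step 10**
Reactants: 19 4-alkoxyflavan
Product: 21 (2R,3S)-5,7-bis(benzyloxy)-3-{2-(benzyloxy)-5-[5,7-bis(benzyloxy)-4-oxo-4H-chromen-2-yl]phenyl}-2-[4-(benzyloxy)phenyl]-2,3-dihydro-4H-chromen-4-one, via hemiketal 20 (not isolated)
Conditions: DDQ (2 equiv), CH2Cl2/pH 7 phosphate buffer (10:1), 0 °C→rt
Reagents that add atoms: water, O
Why: DDQ oxidation of the C4–H bond, which is benzylic to the trialkoxy ring A and α to oxygen (the oxidative cleavage known for electron-rich benzylic ethers and for C4 of 5,7-dialkoxyflavans), should give in wet solvent the hemiketal, which collapses to the aryl ketone with release of the auxiliary alcohol while the trans C2/C3 centres are not involved.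

**Step 11**
Reactants: 21 hexabenzyl ether
Product: 22 (2R,3S)-3-[5-(5,7-dihydroxy-4-oxo-4H-chromen-2-yl)-2-hydroxyphenyl]-5,7-dihydroxy-2-(4-hydroxyphenyl)-2,3-dihydro-4H-chromen-4-one (target)
Conditions: H2 (1 atm), Pd/C (10%), THF/MeOH (1:1), rt
Reagents that add atoms: none
Why: Hydrogenolysis of the six aryl benzyl ethers under neutral conditions avoids the base- or acid-induced ring opening that would racemize C2 and should leave both carbonyl groups and the flavone double bond untouched at atmospheric pressure.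

**Compound list**
1 | 4-(benzyloxy)benzaldehyde | O=Cc1ccc(OCc2ccccc2)cc1 | starting material
2 | 1-(benzyloxy)-4-(dimethoxymethyl)benzene | COC(OC)c1ccc(OCc2ccccc2)cc1 | intermediate
3 | 3,5-bis(benzyloxy)phenol | Oc1cc(OCc2ccccc2)cc(OCc2ccccc2)c1 | starting material
4 | 1-(benzyloxy)-4-[chloro(methoxy)methyl]benzene (racemic α-chloro ether) | COC(Cl)c1ccc(OCc2ccccc2)cc1 | intermediate
5 | 1,3-bis(benzyloxy)-5-{[4-(benzyloxy)phenyl](methoxy)methoxy}benzene (racemic) | COC(Oc1cc(OCc2ccccc2)cc(OCc2ccccc2)c1)c1ccc(OCc2ccccc2)cc1 | intermediate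
6 | 1-[2,4-bis(benzyloxy)-6-hydroxyphenyl]ethan-1-one | CC(=O)c1c(O)cc(OCc2ccccc2)cc1OCc1ccccc1 | starting material
7 | 4-(benzyloxy)-3-bromobenzaldehyde | O=Cc1ccc(OCc2ccccc2)c(Br)c1 | starting material
8 | (E)-1-[2,4-bis(benzyloxy)-6-hydroxyphenyl]-3-[4-(benzyloxy)-3-bromophenyl]prop-2-en-1-one | O=C(/C=C/c1ccc(OCc2ccccc2)c(Br)c1)c1c(O)cc(OCc2ccccc2)cc1OCc1ccccc1 | intermediate
9 | 5,7-bis(benzyloxy)-2-[4-(benzyloxy)-3-bromophenyl]-4H-chromen-4-one | O=c1cc(-c2ccc(OCc3ccccc3)c(Br)c2)oc2cc(OCc3ccccc3)cc(OCc3ccccc3)c12 | intermediate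
10 | (1R,2S)-2-phenylcyclohexan-1-ol | O[C@@H]1CCCC[C@H]1c1ccccc1 | starting material
11 | potassium (1R,2S)-2-phenylcyclohexan-1-olate | [K+].[O-][C@@H]1CCCC[C@H]1c1ccccc1 | intermediate
12 | (1R,2S)-1-{[(E)-1,2-dichloroethenyl]oxy}-2-phenylcyclohexane | Cl/C=C(/Cl)O[C@@H]1CCCC[C@H]1c1ccccc1 | intermediate
13 | lithium {[(1R,2S)-2-phenylcyclohexyl]oxy}acetylide | [Li]C#CO[C@@H]1CCCC[C@H]1c1ccccc1 | intermediate
14 | (1R,2S)-1-(ethynyloxy)-2-phenylcyclohexane | C#CO[C@@H]1CCCC[C@H]1c1ccccc1 | intermediate
15 | 4,4,5,5-tetramethyl-2-[(E)-2-{[(1R,2S)-2-phenylcyclohexyl]oxy}ethenyl]-1,3,2-dioxaborolane | CC1(C)OB(/C=C/O[C@@H]2CCCC[C@H]2c2ccccc2)OC1(C)C | intermediate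
16 | 5,7-bis(benzyloxy)-2-{4-(benzyloxy)-3-[(E)-2-{[(1R,2S)-2-phenylcyclohexyl]oxy}ethenyl]phenyl}-4H-chromen-4-one | O=c1cc(-c2ccc(OCc3ccccc3)c(/C=C/O[C@@H]3CCCC[C@H]3c3ccccc3)c2)oc2cc(OCc3ccccc3)cc(OCc3ccccc3)c12 | intermediate
17 | (E)-[3,5-bis(benzyloxy)phenyl][4-(benzyloxy)benzylidene]oxonium triflate | c1ccccc1COc1ccc(/C=[O+]/c2cc(OCc3ccccc3)cc(OCc3ccccc3)c2)cc1.[O-]S(=O)(=O)C(F)(F)F | intermediate
18 | O-[(1R,2S)-2-phenylcyclohexyl] oxocarbenium triflate of 3-[3,5-bis(benzyloxy)phenoxy]-3-[4-(benzyloxy)phenyl]-2-{2-(benzyloxy)-5-[5,7-bis(benzyloxy)-4-oxo-4H-chromen-2-yl]phenyl}propanal (C2–C3 bond formed, ring C open, carbon centres as in 19) | [O+](=C[C@@H](c1cc(-c2cc(=O)c3c(OCc4ccccc4)cc(OCc4ccccc4)cc3o2)ccc1OCc1ccccc1)[C@H](c1ccc(OCc2ccccc2)cc1)Oc1cc(OCc2ccccc2)cc(OCc2ccccc2)c1)[C@@H]1CCCC[C@H]1c1ccccc1.[O-]S(=O)(=O)C(F)(F)F | intermediate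
19 | 5,7-bis(benzyloxy)-2-{4-(benzyloxy)-3-[(2R,3R,4R)-5,7-bis(benzyloxy)-2-[4-(benzyloxy)phenyl]-4-{[(1R,2S)-2-phenylcyclohexyl]oxy}-3,4-dihydro-2H-chromen-3-yl]phenyl}-4H-chromen-4-one | O([C@@H]1CCCC[C@H]1c1ccccc1)[C@H]1c2c(OCc3ccccc3)cc(OCc3ccccc3)cc2O[C@@H](c2ccc(OCc3ccccc3)cc2)[C@@H]1c1cc(-c2cc(=O)c3c(OCc4ccccc4)cc(OCc4ccccc4)cc3o2)ccc1OCc1ccccc1 | intermediate
20 | C4 hemiketal of 21: (2R,3S)-4-hydroxy-4-{[(1R,2S)-2-phenylcyclohexyl]oxy} analogue of 19 (C4 configuration undefined) | O([C@@H]1CCCC[C@H]1c1ccccc1)C1(O)c2c(OCc3ccccc3)cc(OCc3ccccc3)cc2O[C@@H](c2ccc(OCc3ccccc3)cc2)[C@@H]1c1cc(-c2cc(=O)c3c(OCc4ccccc4)cc(OCc4ccccc4)cc3o2)ccc1OCc1ccccc1 | intermediate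
21 | (2R,3S)-5,7-bis(benzyloxy)-3-{2-(benzyloxy)-5-[5,7-bis(benzyloxy)-4-oxo-4H-chromen-2-yl]phenyl}-2-[4-(benzyloxy)phenyl]-2,3-dihydro-4H-chromen-4-one | O=C1c2c(OCc3ccccc3)cc(OCc3ccccc3)cc2O[C@@H](c2ccc(OCc3ccccc3)cc2)[C@@H]1c1cc(-c2cc(=O)c3c(OCc4ccccc4)cc(OCc4ccccc4)cc3o2)ccc1OCc1ccccc1 | intermediate
22 | (2R,3S)-3-[5-(5,7-dihydroxy-4-oxo-4H-chromen-2-yl)-2-hydroxyphenyl]-5,7-dihydroxy-2-(4-hydroxyphenyl)-2,3-dihydro-4H-chromen-4-one | O=C1c2c(O)cc(O)cc2O[C@@H](c2ccc(O)cc2)[C@@H]1c1cc(-c2cc(=O)c3c(O)cc(O)cc3o2)ccc1O | target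

**Step count**
Total: 11 steps. Longest linear sequence: 7 steps (steps 5, 6, 7, 8, 9, 10, 11, from 10 to 22).

**Steps most likely to fail**

Step 9. The enol ether may be attacked with poor facial or anti/syn selectivity. The acetal may ionize by loss of the aryloxy group instead of methoxide. The cation may alkylate ring A of a second molecule. The C4 ether of the product may ionize and eliminate under the Lewis acid. The fallback uses known chemistry, builds ring C first and makes the C3–aryl bond last. It sets out from 6 and 9 and comes back at 21. Compound 6 is heated with N,N-dimethylformamide dimethyl acetal to give (E)-1-[2,4-bis(benzyloxy)-6-hydroxyphenyl]-3-(dimethylamino)prop-2-en-1-one F1, which should close with HCl in CH2Cl2 to 5,7-bis(benzyloxy)-4H-chromen-4-one F2. Asymmetric conjugate addition of [4-(benzyloxy)phenyl]boronic acid, catalysed by Pd(OCOCF3)2 and the t-BuPyOx enantiomer that delivers the 2R product (NH4PF6, H2O, ClCH2CH2Cl, 60 °C), should give (2R)-5,7-bis(benzyloxy)-2-[4-(benzyloxy)phenyl]-2,3-dihydro-4H-chromen-4-one F3. Palladium-catalysed α-arylation of ketone F3 with bromide 9 (Pd(OAc)2, XPhos, K3PO4, toluene, 80 °C) should then give 21, with C3 settling trans to the C2 aryl group by enolization. The route continues with step 11.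

Step 10. Hydride abstraction may compete at C2, or loss of the C3 proton may lead to the flav-3-ene and further dehydrogenation. The fallback replaces oxidative cleavage by solvolysis and alcohol oxidation. It sets out from 19 and comes back at 21. HCl (0.1 M) in THF/H2O at rt should ionize the C4–O bond through the benzylic cation stabilized by ring A and give, with release of the auxiliary, (2R,3R)-5,7-bis(benzyloxy)-3-{2-(benzyloxy)-5-[5,7-bis(benzyloxy)-4-oxo-4H-chromen-2-yl]phenyl}-2-[4-(benzyloxy)phenyl]-3,4-dihydro-2H-chromen-4-ol (C4 epimers) F4. Dess–Martin oxidation (NaHCO3, CH2Cl2, rt) should then give 21.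

Step 11. Hydrogenolysis of the benzylic C2–O1 bond of the flavanone or saturation of the flavone C2=C3 bond may set in before all six benzyl groups are removed, and low solubility of partly deprotected material may stall the reaction. The fallback is a non-reductive debenzylation. It sets out from 21 and comes back at 22: BCl3 (excess) with pentamethylbenzene as benzyl cation scavenger, CH2Cl2, −78 °C, then MeOH. It makes no new compound (F0).

**Further compounds**
F1 | step 9 | (E)-1-[2,4-bis(benzyloxy)-6-hydroxyphenyl]-3-(dimethylamino)prop-2-en-1-one | CN(C)/C=C/C(=O)c1c(O)cc(OCc2ccccc2)cc1OCc1ccccc1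
F2 | step 9 | 5,7-bis(benzyloxy)-4H-chromen-4-one | O=c1ccoc2cc(OCc3ccccc3)cc(OCc3ccccc3)c12
F3 | step 9 | (2R)-5,7-bis(benzyloxy)-2-[4-(benzyloxy)phenyl]-2,3-dihydro-4H-chromen-4-one | O=C1C[C@H](c2ccc(OCc3ccccc3)cc2)Oc2cc(OCc3ccccc3)cc(OCc3ccccc3)c12
F4 | step 10 | (2R,3R)-5,7-bis(benzyloxy)-3-{2-(benzyloxy)-5-[5,7-bis(benzyloxy)-4-oxo-4H-chromen-2-yl]phenyl}-2-[4-(benzyloxy)phenyl]-3,4-dihydro-2H-chromen-4-ol (C4 epimers) | OC1c2c(OCc3ccccc3)cc(OCc3ccccc3)cc2O[C@@H](c2ccc(OCc3ccccc3)cc2)[C@@H]1c1cc(-c2cc(=O)c3c(OCc4ccccc4)cc(OCc4ccccc4)cc3o2)ccc1OCc1ccccc1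
F0 | step 11 | none | none
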